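A percentage point is the unit here, and a repeated reading scatters by 1 percentage point, so I base the decision about Tuesday's flask on a quantity and not on one step between readings. The decision is whether to stop the flask when the feed ends at 5.0 d, or to leave it stirring to 10 d with the charges unchanged.

| flask | first end groups | second end groups | remark | time |
|---|---|---|---|---|
| Tuesday's | 0.25 M | 0.95 equiv (fed, over 5.0 d) | the very flask that is asked about, followed so far; the fed solution adds 0.50 times the starting volume |  |
| Thursday's | 0.50 M | 0.95 equiv (fed, over 5.0 d) | run made earlier; the fed solution adds 0.50 times the starting volume |  |
| flask | 0.25 M | 0.950 equiv (fed, over 5.0 d) | the fed solution adds 0.50 times the starting volume | 10 d |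

| run | time / d | links / % |
|---|---|---|
| Tuesday's | 0.625 | 2.7 |
| Tuesday's | 1.25 | 8.5 |
| Tuesday's | 1.67 | 12.7 |
| Tuesday's | 2.50 | 21.9 |
| Tuesday's | 3.00 | 29.6 |
| Thursday's | 0.333 | 0.2 |
| Thursday's | 1.04 | 9.8 |
| Thursday's | 1.67 | 20.8 |
| Thursday's | 3.00 | 34.9 |
| Thursday's | 4.00 | 46.6 |

(standard deviation of a reading: 1 percentage point)

* at 10 d, what has stopped the reaction, if anything has (the second end groups has run out first / forward and back rates have come level / all of the first end groups has reacted / it is still moving)
* the links standing at 10 d, as a percentage of the first end groups charged

- charges are per starting volume, the dose included; the dosed solution carries all of it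
- the reaction counts as stopped when no species that holds the first end groups changes by six tenths of a point or more over the second half of the time

I start from Thursday's last reading, at 4.00 d, when second end groups equal to 76.0% of the first end groups had been fed and 46.6% stood as links:

Q = [links]² / ([first end groups unlinked] · [second end groups unlinked]) = 1.38

This share quotient, a reaction quotient with two terms above and two below so that the volume cancels, is my bet on the form, because neither run reaches a level that could test it. Thursday's links were still rising, so I read Q as a floor on the level quotient and carry it to the lower concentration. With the whole charge in, the floor gives:

x² = Q(1 − x)(0.950 − x), so x = 52.7%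

I commit to at least that many links. Tuesday's flask has Q = 0.454 at its last reading, at 3.00 d, below the floor. Held at that run's mean pace, its links reach an estimated 49.3% when the feed ends at 5.0 d, which is 3.4 points short of my floor. That gap is above the scatter of 1 point, and the stopping rule allows 0.6 points over the second half of the time, so I call the flask still moving and leave it stirring.

The forecast says it is still moving, with 50% links, below my floor, on the ground that “links still rise about 6 points between 5 and 10 d”.

    first end groups + second end groups ⇌ links + released group (K = 3.00, k = 6.09 × 10⁻⁵ L mol⁻¹ s⁻¹)
    first end groups ⇌ dormant form (K = 0.410, k = 7.17 × 10⁻⁶ s⁻¹)

The flask gives 57.6% links and the verdict it is still moving: the largest change of a share over the second half of the time is 9.6 points, and at 100 d links stand at 57.8%. With the dormant form counted among the unlinked first end groups, Q at 10 d is 2.09, above the floor. Put into the same flask charged with 0.380 equiv of second end groups, this Q reckons 31.2% links, and that flask stands at 31.0%.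

(The data are simulated with constants of no real substance; scatter was added.)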